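**Plan**

- Retrosynthetic cuts: the lactone C6′–O bond (oxidative lactonisation of a 1,4-diol); the peroxide bonds O–C1′ (SN2) and O–C4′ (epoxide perhydrolysis); C13–C1′ (CrCl2/NiCl2 coupling of a C13 enol triflate with a C1′–C6′ aldehyde); the C18 ester back to a 6α,18-ether, and that C18–O bond back to an unactivated 4α-methyl group.
- Forward order: (+)-larixol supplies rings A and B with the 6α-hydroxyl; the 8(17)-alkene becomes the 8α-carbinol and the side chain the C13 methyl ketone; C–H etherification closes a temporary tetrahydrofuran (C18–O–C6); RuO4, then hydroxide and MeI, open it to the C18 methyl ester; triflate and aldehyde are joined; the 1,2-dioxane closes by hydroperoxide alkylation and the γ-lactone closes last.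
- Enabling feature: on the trans-decalin the equatorial 6α-oxygen (ring B) and the equatorial 4α-methyl C18 (ring A) flank C5 in a peri array (model distance O···C18 about 2.5 Å, O···C19 about 3.5 Å), so an oxygen radical on C6 reaches only C18 through the six-membered O–C6–C5–C4–C18–H transition state.
- Stereochemistry: C5, C6, C9 and C10 come from larixol; C8 from α-face epoxidation and hydride opening; C4 from the key step; C1′ from a CBS reduction followed by SN2 inversion; C3′ and C4′ from a Shi epoxidation with inversion at C4′ on perhydrolysis.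
- Numbering: labdane numbers for the core; C1′–C6′ for the aldehyde-derived carbons (C1′ on C13, C3′ the lactone carbinol carbon, C4′ the methyl-bearing peroxy carbon, C6′ the lactone carbonyl).

Key step: step 7

Remark: read as written, the target has the γ-lactone trans-fused to the 1,2-dioxane with the C13 substituent axial, (1′R,3′S,4′R) = dioxane (3R,4aS,7aR); the route is built for exactly this isomer.
Remark: (+)-larixol is used as purchased; its C13 configuration is immaterial because C13 becomes a carbonyl in step 3.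

**Route**

Step 1
Reactants: 1 (+)-larixol, (13S)-labda-8(17),14-diene-6α,13-diol
Product: 2 (13S)-8α,17-epoxylabd-14-ene-6α,13-diol
Conditions: mCPBA (1.05 equiv), NaHCO3, CH2Cl2, 0 °C
Reagents that add atoms: 3-chloroperoxybenzoic acid, OOC(=O)c1cccc(Cl)c1
Why: Prilezhaev epoxidation should pick the electron-richer 1,1-disubstituted 8(17)-alkene over the monosubstituted vinyl group, and the peracid should approach from the α-face because the axial C20 methyl screens the β-face, which makes the new C8–O bond α (equatorial).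

Step 2
Reactants: 2 (13S)-8α,17-epoxylabd-14-ene-6α,13-diol
Product: 3 (13S)-labd-14-ene-6α,8α,13-triol
Conditions: LiAlH4, THF, 0 °C to reflux; aqueous NaOH work-up
Reagents that add atoms: none
Why: SN2 hydride opening of the spiro-epoxide at the unhindered primary C17 leaves the 8α-oxygen as a tertiary alcohol and turns C17 into the 8β-methyl, so C8 keeps the configuration set in step 1.

Step 3
Reactants: 3 (13S)-labd-14-ene-6α,8α,13-triol
Product: 4 6α,8α-dihydroxy-14,15-dinorlabdan-13-one
Conditions: KMnO4, MgSO4, acetone/H2O, 0 °C to rt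
Reagents that add atoms: none
Why: Permanganate hydroxylates the vinyl group and cleaves the resulting 13,14,15-triol (oxidative glycol cleavage), the standard degradation of a sclareol-type side chain to the C13 methyl ketone, while the hindered ring hydroxyls should survive the buffered medium.

Step 4
Reactants: 4 6α,8α-dihydroxy-14,15-dinorlabdan-13-one
Product: 5 6α-acetoxy-8α-hydroxy-14,15-dinorlabdan-13-one
Conditions: Ac2O, pyridine, DMAP (cat.), CH2Cl2, rt
Reagents that add atoms: acetic anhydride, CC(=O)OC(C)=O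
Why: Nucleophilic-catalysed acylation takes the secondary equatorial 6α-hydroxyl and leaves the tertiary 8α-hydroxyl free, which differentiates the two oxygens.

Step 5
Reactants: 5 6α-acetoxy-8α-hydroxy-14,15-dinorlabdan-13-one
Product: 6 6α-acetoxy-8α-(triethylsilyloxy)-14,15-dinorlabdan-13-one
Conditions: Et3SiOTf, 2,6-lutidine, CH2Cl2, −78 to 0 °C
Reagents that add atoms: triethylsilyl trifluoromethanesulfonate, CC[Si](CC)(CC)OS(=O)(=O)C(F)(F)F
Why: A silyl triflate with a hindered base silylates the tertiary alcohol, and the low temperature keeps the methyl ketone from being converted into an enol silyl ether.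

Step 6
Reactants: 6 6α-acetoxy-8α-(triethylsilyloxy)-14,15-dinorlabdan-13-one
Product: 7 6α-hydroxy-8α-(triethylsilyloxy)-14,15-dinorlabdan-13-one
Conditions: K2CO3, MeOH, rt
Reagents that add atoms: none
Why: Base-catalysed transesterification removes the acetate while the hindered tertiary triethylsilyl ether is stable to methanolic carbonate, so only the 6α-hydroxyl is free for the next step.

Step 7
Reactants: 7 6α-hydroxy-8α-(triethylsilyloxy)-14,15-dinorlabdan-13-one
Product: 10 6α,18-epoxy-8α-(triethylsilyloxy)-14,15-dinorlabdan-13-one, via C6 hypoiodite 8 (not isolated), via 18-iodo-6α-alcohol 9 (not isolated)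
Conditions: PhI(OAc)2 (1.6 equiv), I2 (1.0 equiv), cyclohexane, tungsten-lamp irradiation, 40 °C
Reagents that add atoms: none
Why: PhI(OAc)2 and I2 form acetyl hypoiodite, which converts the 6α-hydroxyl into the hypoiodite 8; light homolyses the O–I bond, the C6 alkoxy radical takes a hydrogen from C18 through a chair-like six-membered transition state (1,5-hydrogen transfer), the C18 radical is capped by iodine to give 9, and the iodide, activated by further oxidation at iodine, is displaced by the 6α-oxygen. The closest known reaction type is the hypoiodite (Suárez-type) remote functionalisation that turns steroidal 6β-alcohols into 6β,19-ethers, applied here to the geometrically equivalent equatorial–equatorial peri pair. The tetrahydrofuran ring (O, C6, C5, C4, C18) closes in the 5-exo-tet mode. The new stereocentre C4 is fixed by the substrate, because the rigid trans-decalin holds the 6α-oxygen close to the 4α-methyl and well away from the 4β-methyl, so only the α-methyl is oxidised and the β-methyl stays as C19. The step needs site selectivity for C18 over C19, C20 and C17, and over β-scission or reaction at another oxygen; the equatorial C6–O vector secures the first, hydrogen transfer across the short peri contact should outrun C5–C6 cleavage, and the 8α-hydroxyl is silylated so that no second alkoxy radical can form.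

Step 8
Reactants: 10 6α,18-epoxy-8α-(triethylsilyloxy)-14,15-dinorlabdan-13-one
Product: 11 13-oxo-8α-(triethylsilyloxy)-14,15-dinorlabdan-18,6α-olide
Conditions: RuCl3 hydrate (5 mol%), NaIO4 (4 equiv), CCl4/MeCN/H2O, rt
Reagents that add atoms: sodium periodate, [Na+].[O-]I(=O)(=O)=O
Why: RuO4 generated in situ oxidises the ether α-methylene to the lactone carbonyl, and C18 should react in preference to the C6 methine, whose axial hydrogen is flanked by the three syn-axial methyls C17, C19 and C20 (the same reaction type converts steroidal 6β,19-ethers into lactones).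

Step 9
Reactants: 11 13-oxo-8α-(triethylsilyloxy)-14,15-dinorlabdan-18,6α-olide
Product: 13 methyl 6α-hydroxy-13-oxo-8α-(triethylsilyloxy)-14,15-dinorlabdan-18-oate, via potassium 18-carboxylate 12 (not isolated)
Conditions: KOH, MeOH/H2O, 50 °C; evaporate; then MeI, KHCO3, DMF, rt; product used at once
Reagents that add atoms: potassium hydroxide, [K+].[OH-]; iodomethane, CI
Why: Saponification to the carboxylate followed by SN2 O-methylation of that salt opens the lactone irreversibly and so avoids the lactone/hydroxy-ester equilibrium that a direct methanolysis of a γ-lactone would face; no stereocentre is touched.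

Step 10
Reactants: 13 methyl 6α-hydroxy-13-oxo-8α-(triethylsilyloxy)-14,15-dinorlabdan-18-oate
Product: 14 methyl 13-oxo-6α,8α-bis(triethylsilyloxy)-14,15-dinorlabdan-18-oate
Conditions: Et3SiOTf, 2,6-lutidine, CH2Cl2, −78 °C
Reagents that add atoms: triethylsilyl trifluoromethanesulfonate, CC[Si](CC)(CC)OS(=O)(=O)C(F)(F)F
Why: Silylation of the 6α-hydroxyl blocks relactonisation and protects this alcohol from the base of step 11 and the oxidant of step 16.

Step 11
Reactants: 14 methyl 13-oxo-6α,8α-bis(triethylsilyloxy)-14,15-dinorlabdan-18-oate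
Product: 15 methyl 6α,8α-bis(triethylsilyloxy)-13-(trifluoromethanesulfonyloxy)-14,15-dinorlabd-13(16)-en-18-oate
Conditions: KN(SiMe3)2, THF, −78 °C; then PhNTf2, −78 to −20 °C
Reagents that add atoms: N-phenylbis(trifluoromethanesulfonimide), O=S(=O)(N(c1ccccc1)S(=O)(=O)C(F)(F)F)C(F)(F)F
Why: Kinetic deprotonation of the methyl ketone at the methyl group and O-triflation of the terminal enolate give the 1,1-disubstituted enol triflate; the C18 ester sits on a quaternary carbon and cannot enolise.

Step 12
Reactants: 16 3-butyn-1-ol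
Product: 17 tert-butyl(but-3-yn-1-yloxy)diphenylsilane
Conditions: t-BuPh2SiCl, imidazole, DMF, rt
Reagents that add atoms: tert-butyl(chloro)diphenylsilane, CC(C)(C)[Si](Cl)(c1ccccc1)c1ccccc1
Why: Standard silylation of the primary alcohol; the tert-butyldiphenylsilyl ether is chosen because it should withstand the acidic perhydrolysis of step 20.

Step 13
Reactants: 17 tert-butyl(but-3-yn-1-yloxy)diphenylsilane
Product: 20 (E)-6-(tert-butyldiphenylsilyloxy)-4-methylhex-3-en-1-ol, via alkenyldimethylalane 18 (not isolated), via lithium alkenylaluminate 19 (not isolated)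
Conditions: AlMe3, Cp2ZrCl2 (25 mol%), CH2Cl2, 0 °C to rt; evaporate, hexane; n-BuLi, 0 °C; oxirane, THF, −78 °C to rt
Reagents that add atoms: trimethylaluminium, C[Al](C)C; oxirane, C1CO1
Why: Negishi carboalumination adds methyl and aluminium syn across the alkyne with methyl on the internal carbon, and the derived aluminate opens oxirane with retention at the alkenyl carbon, which fixes the E trisubstituted alkene (new CH2 cis to methyl).

Step 14
Reactants: 20 (E)-6-(tert-butyldiphenylsilyloxy)-4-methylhex-3-en-1-ol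
Product: 21 (E)-6-(tert-butyldiphenylsilyloxy)-4-methylhex-3-enal
Conditions: Dess–Martin periodinane, NaHCO3, CH2Cl2, 0 °C; used at once
Reagents that add atoms: none
Why: Buffered Dess–Martin oxidation gives the β,γ-unsaturated aldehyde under non-basic conditions, so the double bond should stay out of conjugation if the aldehyde is used directly.

Step 15
Reactants: 15 the C13 enol triflate; 21 (E)-6-(tert-butyldiphenylsilyloxy)-4-methylhex-3-enal
Product: 22 methyl 13-[(3′E)-6′-(tert-butyldiphenylsilyloxy)-1′-hydroxy-4′-methylhex-3′-en-1′-yl]-6α,8α-bis(triethylsilyloxy)-14,15-dinorlabd-13(16)-en-18-oate (both C1′ epimers)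
Conditions: CrCl2 (4 equiv), NiCl2 (2 mol%), DMF, rt
Reagents that add atoms: none
Why: Nozaki–Hiyama–Kishi coupling (nickel inserts into the alkenyl triflate, the alkenyl group passes to chromium and adds only to the aldehyde) forms the C13–C1′ bond without touching the ester or silyl ethers; no control at C1′ is expected, which steps 16 and 17 correct.

Step 16
Reactants: 22 the C1′ epimeric allylic alcohols
Product: 23 methyl 13-[(3′E)-6′-(tert-butyldiphenylsilyloxy)-4′-methyl-1′-oxohex-3′-en-1′-yl]-6α,8α-bis(triethylsilyloxy)-14,15-dinorlabd-13(16)-en-18-oate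
Conditions: Dess–Martin periodinane, NaHCO3, CH2Cl2, 0 °C
Reagents that add atoms: none
Why: Mild buffered oxidation of the allylic alcohol converges both epimers on one α-methylene ketone.

Step 17
Reactants: 23 the α-methylene ketone
Product: 24 the (1′S)-allylic alcohol, methyl 13-[(1′S,3′E)-6′-(tert-butyldiphenylsilyloxy)-1′-hydroxy-4′-methylhex-3′-en-1′-yl]-6α,8α-bis(triethylsilyloxy)-14,15-dinorlabd-13(16)-en-18-oate
Conditions: (R)-2-methyl-CBS-oxazaborolidine (0.5 equiv), catecholborane, toluene, −78 °C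
Reagents that add atoms: none
Why: Corey–Bakshi–Shibata reduction with the α-branched alkenyl group as the large substituent and the C2′ methylene as the small one should deliver hydride under catalyst control to give the 1′S carbinol with the (R)-catalyst, and catecholborane at low temperature leaves the isolated alkene alone.

Step 18
Reactants: 24 the (1′S)-allylic alcohol
Product: 25 the (1′S,3′S,4′S)-3′,4′-epoxy alcohol
Conditions: L-fructose-derived (ent) Shi ketone (0.5 equiv), Oxone (2KHSO5·KHSO4·K2SO4), K2CO3, Bu4NHSO4, MeCN/dimethoxymethane/aqueous Na2B4O7–Na2EDTA buffer (pH about 10.5), 0 °C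
Reagents that add atoms: potassium peroxymonosulfate, [K+].[O-]S(=O)(=O)OO
Why: Shi epoxidation is effective for E-trisubstituted alkenes and poor for terminal 1,1-disubstituted ones, so the chiral dioxirane should oxidise only C3′=C4′, and the enantiomeric ketone is needed because the D-fructose ketone gives the R,R series with this alkene class.

Step 19
Reactants: 25 the (1′S,3′S,4′S)-epoxy alcohol
Product: 26 the (1′S,3′S,4′S)-3′,4′-epoxy 1′-methanesulfonate
Conditions: Ms2O, Et3N, CH2Cl2, −40 °C; cold work-up, used crude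
Reagents that add atoms: methanesulfonic anhydride, CS(=O)(=O)OS(C)(=O)=O
Why: Sulfonylation activates C1′ with retention, and the anhydride is used instead of the chloride so that no chloride is present to displace the allylic sulfonate.

Step 20
Reactants: 26 the epoxy methanesulfonate
Product: 28 methyl 13-[(3R,5S,6R)-6-(2-(tert-butyldiphenylsilyloxy)ethyl)-5-hydroxy-6-methyl-1,2-dioxan-3-yl]-6α,8α-bis(triethylsilyloxy)-14,15-dinorlabd-13(16)-en-18-oate, via 4′-hydroperoxy-3′-hydroxy mesylate 27 (not isolated)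
Conditions: anhydrous H2O2 in Et2O, H3PMo12O40 (5 mol%), 0 °C to rt; aqueous wash; then Cs2CO3, DMF, 0 °C
Reagents that add atoms: hydrogen peroxide, OO
Why: Acid-catalysed perhydrolysis opens the trisubstituted epoxide at the tertiary C4′ with inversion to give the (3′S,4′R) β-hydroxy hydroperoxide, and the caesium hydroperoxide then displaces the C1′ sulfonate intramolecularly (6-exo-tet SN2, inversion to 1′R), which places the C13 substituent trans to the C4′ methyl as the target requires.

Step 21
Reactants: 28 the silylated dioxane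
Product: 29 methyl 6α,8α-dihydroxy-13-[(3R,5S,6R)-5-hydroxy-6-(2-hydroxyethyl)-6-methyl-1,2-dioxan-3-yl]-14,15-dinorlabd-13(16)-en-18-oate
Conditions: HF·pyridine, pyridine, THF, 0 °C to rt
Reagents that add atoms: none
Why: Buffered fluoride cleaves the two triethylsilyl ethers and the tert-butyldiphenylsilyl ether without base, which avoids base-induced fragmentation of the peroxide; any silyl group already lost in step 20 converges here.

Step 22
Reactants: 29 the tetraol
Product: 32 the target, methyl 6α,8α-dihydroxy-13-[(3R,4aS,7aR)-7a-methyl-6-oxotetrahydro-3H-furo[3,2-c][1,2]dioxin-3-yl]-14,15-dinorlabd-13(16)-en-18-oate, via hydroxy aldehyde 30 (not isolated), via lactol 31 (not isolated)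
Conditions: TEMPO (20 mol%), PhI(OAc)2 (2.5 equiv), CH2Cl2, rt
Reagents that add atoms: none
Why: The oxoammonium oxidant takes the primary alcohol selectively, the aldehyde is trapped by the equatorial C3′ hydroxyl as a trans-fused lactol and this is oxidised on to the γ-lactone (oxidative lactonisation of a 1,4-diol), while the hindered secondary 6α-hydroxyl, the tertiary 8α-hydroxyl and the peroxide should not react.

**Compound list**

1 | (+)-larixol, (13S)-labda-8(17),14-diene-6α,13-diol | C=C[C@@](C)(O)CC[C@@H]1[C@@]2(C)CCCC(C)(C)[C@@H]2[C@@H](O)CC1=C | starting material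
2 | (13S)-8α,17-epoxylabd-14-ene-6α,13-diol | C=C[C@@](C)(O)CC[C@@H]1[C@@]2(C)CCCC(C)(C)[C@@H]2[C@@H](O)C[C@]13CO3 | intermediate
3 | (13S)-labd-14-ene-6α,8α,13-triol | C=C[C@@](C)(O)CC[C@@H]1[C@@]2(C)CCCC(C)(C)[C@@H]2[C@@H](O)C[C@@]1(C)O | intermediate
4 | 6α,8α-dihydroxy-14,15-dinorlabdan-13-one | CC(=O)CC[C@@H]1[C@@]2(C)CCCC(C)(C)[C@@H]2[C@@H](O)C[C@@]1(C)O | intermediate
5 | 6α-acetoxy-8α-hydroxy-14,15-dinorlabdan-13-one | CC(=O)CC[C@@H]1[C@@]2(C)CCCC(C)(C)[C@@H]2[C@@H](OC(C)=O)C[C@@]1(C)O | intermediate
6 | 6α-acetoxy-8α-(triethylsilyloxy)-14,15-dinorlabdan-13-one | CC(=O)CC[C@@H]1[C@@]2(C)CCCC(C)(C)[C@@H]2[C@@H](OC(C)=O)C[C@@]1(C)O[Si](CC)(CC)CC | intermediate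
7 | 6α-hydroxy-8α-(triethylsilyloxy)-14,15-dinorlabdan-13-one (key-step precursor) | CC(=O)CC[C@@H]1[C@@]2(C)CCCC(C)(C)[C@@H]2[C@@H](O)C[C@@]1(C)O[Si](CC)(CC)CC | intermediate
8 | C6 hypoiodite of 7 | CC(=O)CC[C@@H]1[C@@]2(C)CCCC(C)(C)[C@@H]2[C@@H](OI)C[C@@]1(C)O[Si](CC)(CC)CC | intermediate (not isolated)
9 | 6α-hydroxy-18-iodo-8α-(triethylsilyloxy)-14,15-dinorlabdan-13-one | CC(=O)CC[C@@H]1[C@@]2(C)CCC[C@@](C)(CI)[C@@H]2[C@@H](O)C[C@@]1(C)O[Si](CC)(CC)CC | intermediate (not isolated)
10 | 6α,18-epoxy-8α-(triethylsilyloxy)-14,15-dinorlabdan-13-one (key-step product) | CC(=O)CC[C@@H]1[C@@]2(C)CCC[C@@]3(C)CO[C@H]([C@H]23)C[C@@]1(C)O[Si](CC)(CC)CC | intermediate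
11 | 13-oxo-8α-(triethylsilyloxy)-14,15-dinorlabdan-18,6α-olide | CC(=O)CC[C@@H]1[C@@]2(C)CCC[C@@]3(C)C(=O)O[C@H]([C@H]23)C[C@@]1(C)O[Si](CC)(CC)CC | intermediate
12 | potassium 6α-hydroxy-13-oxo-8α-(triethylsilyloxy)-14,15-dinorlabdan-18-oate | CC(=O)CC[C@@H]1[C@@]2(C)CCC[C@@](C)(C(=O)[O-])[C@@H]2[C@@H](O)C[C@@]1(C)O[Si](CC)(CC)CC.[K+] | intermediate (not isolated)
13 | methyl 6α-hydroxy-13-oxo-8α-(triethylsilyloxy)-14,15-dinorlabdan-18-oate | CC(=O)CC[C@@H]1[C@@]2(C)CCC[C@@](C)(C(=O)OC)[C@@H]2[C@@H](O)C[C@@]1(C)O[Si](CC)(CC)CC | intermediate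
14 | methyl 13-oxo-6α,8α-bis(triethylsilyloxy)-14,15-dinorlabdan-18-oate | CC(=O)CC[C@@H]1[C@@]2(C)CCC[C@@](C)(C(=O)OC)[C@@H]2[C@@H](O[Si](CC)(CC)CC)C[C@@]1(C)O[Si](CC)(CC)CC | intermediate
15 | methyl 6α,8α-bis(triethylsilyloxy)-13-(trifluoromethanesulfonyloxy)-14,15-dinorlabd-13(16)-en-18-oate | C=C(OS(=O)(=O)C(F)(F)F)CC[C@@H]1[C@@]2(C)CCC[C@@](C)(C(=O)OC)[C@@H]2[C@@H](O[Si](CC)(CC)CC)C[C@@]1(C)O[Si](CC)(CC)CC | intermediate
16 | 3-butyn-1-ol | C#CCCO | starting material
17 | tert-butyl(but-3-yn-1-yloxy)diphenylsilane | C#CCCO[Si](c1ccccc1)(c1ccccc1)C(C)(C)C | intermediate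
18 | (E)-[4-(tert-butyldiphenylsilyloxy)-2-methylbut-1-enyl]dimethylalane | C/C(CCO[Si](c1ccccc1)(c1ccccc1)C(C)(C)C)=C\[Al](C)C | intermediate (not isolated)
19 | lithium butyl[(E)-4-(tert-butyldiphenylsilyloxy)-2-methylbut-1-enyl]dimethylaluminate | [Li+].CCCC[Al-](C)(C)/C=C(\C)CCO[Si](c1ccccc1)(c1ccccc1)C(C)(C)C | intermediate (not isolated)
20 | (E)-6-(tert-butyldiphenylsilyloxy)-4-methylhex-3-en-1-ol | C/C(CCO[Si](c1ccccc1)(c1ccccc1)C(C)(C)C)=C\CCO | intermediate
21 | (E)-6-(tert-butyldiphenylsilyloxy)-4-methylhex-3-enal | C/C(CCO[Si](c1ccccc1)(c1ccccc1)C(C)(C)C)=C\CC=O | intermediate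
22 | coupled allylic alcohol, both C1′ epimers | C=C(C(O)C/C=C(\C)CCO[Si](c1ccccc1)(c1ccccc1)C(C)(C)C)CC[C@@H]1[C@@]2(C)CCC[C@@](C)(C(=O)OC)[C@@H]2[C@@H](O[Si](CC)(CC)CC)C[C@@]1(C)O[Si](CC)(CC)CC | intermediate
23 | α-methylene ketone (1′-oxo) | C=C(C(=O)C/C=C(\C)CCO[Si](c1ccccc1)(c1ccccc1)C(C)(C)C)CC[C@@H]1[C@@]2(C)CCC[C@@](C)(C(=O)OC)[C@@H]2[C@@H](O[Si](CC)(CC)CC)C[C@@]1(C)O[Si](CC)(CC)CC | intermediate
24 | (1′S)-allylic alcohol | C=C([C@@H](O)C/C=C(\C)CCO[Si](c1ccccc1)(c1ccccc1)C(C)(C)C)CC[C@@H]1[C@@]2(C)CCC[C@@](C)(C(=O)OC)[C@@H]2[C@@H](O[Si](CC)(CC)CC)C[C@@]1(C)O[Si](CC)(CC)CC | intermediate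
25 | (1′S,3′S,4′S)-3′,4′-epoxy alcohol | C=C([C@@H](O)C[C@@H]3O[C@@]3(C)CCO[Si](c4ccccc4)(c5ccccc5)C(C)(C)C)CC[C@@H]1[C@@]2(C)CCC[C@@](C)(C(=O)OC)[C@@H]2[C@@H](O[Si](CC)(CC)CC)C[C@@]1(C)O[Si](CC)(CC)CC | intermediate
26 | (1′S,3′S,4′S)-3′,4′-epoxy 1′-methanesulfonate | C=C([C@@H](OS(C)(=O)=O)C[C@@H]3O[C@@]3(C)CCO[Si](c4ccccc4)(c5ccccc5)C(C)(C)C)CC[C@@H]1[C@@]2(C)CCC[C@@](C)(C(=O)OC)[C@@H]2[C@@H](O[Si](CC)(CC)CC)C[C@@]1(C)O[Si](CC)(CC)CC | intermediate
27 | (1′S,3′S,4′R)-4′-hydroperoxy-3′-hydroxy 1′-methanesulfonate | C=C([C@@H](OS(C)(=O)=O)C[C@H](O)[C@](C)(OO)CCO[Si](c4ccccc4)(c5ccccc5)C(C)(C)C)CC[C@@H]1[C@@]2(C)CCC[C@@](C)(C(=O)OC)[C@@H]2[C@@H](O[Si](CC)(CC)CC)C[C@@]1(C)O[Si](CC)(CC)CC | intermediate (not isolated)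
28 | silylated (3R,5S,6R)-5-hydroxy-1,2-dioxane | C=C(CC[C@@H]1[C@@]2(C)CCC[C@@](C)(C(=O)OC)[C@@H]2[C@@H](O[Si](CC)(CC)CC)C[C@@]1(C)O[Si](CC)(CC)CC)[C@H]3C[C@H](O)[C@@](C)(CCO[Si](c4ccccc4)(c5ccccc5)C(C)(C)C)OO3 | intermediate
29 | dioxane tetraol | C=C(CC[C@@H]1[C@@]2(C)CCC[C@@](C)(C(=O)OC)[C@@H]2[C@@H](O)C[C@@]1(C)O)[C@H]3C[C@H](O)[C@@](C)(CCO)OO3 | intermediate
30 | dioxane hydroxy aldehyde | C=C(CC[C@@H]1[C@@]2(C)CCC[C@@](C)(C(=O)OC)[C@@H]2[C@@H](O)C[C@@]1(C)O)[C@H]3C[C@H](O)[C@@](C)(CC=O)OO3 | intermediate (not isolated)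
31 | trans-fused lactol (anomers) | C=C(CC[C@@H]1[C@@]2(C)CCC[C@@](C)(C(=O)OC)[C@@H]2[C@@H](O)C[C@@]1(C)O)[C@H]3C[C@@H]4OC(O)C[C@@]4(C)OO3 | intermediate (not isolated)
32 | CNP0162504.1 | C=C(CC[C@@H]1[C@@]2(C)CCC[C@@](C)(C(=O)OC)[C@@H]2[C@@H](O)C[C@@]1(C)O)[C@H]1C[C@@H]2OC(=O)C[C@@]2(C)OO1 | target

**Count**

Total step count: 22.
Longest linear sequence: 19 steps (steps 1–11 and 15–22, from larixol); the aldehyde branch (steps 12–14) joins at step 15.

**Steps most likely to fail**

Step 20. The secondary allylic methanesulfonate may ionise or solvolyse in the acidic peroxide medium before the hydroperoxide is in place, with loss of the leaving group or of configurational integrity at C1′; base-induced fragmentation of the finished peroxide is a lesser concern. The fallback sets out from 26 and reverses the order in which the two peroxide C–O bonds are made. The sulfonate is displaced first, under basic non-ionising conditions, by 2-methoxyprop-2-yl hydroperoxide (CsOH·H2O, DMF, 0 °C; intermolecular SN2 with inversion) to give the (1′R)-2-methoxyprop-2-yl peroxide of the epoxide F1. Aqueous acetic acid in THF then releases the (1′R)-hydroperoxy epoxide F2. Catalytic camphorsulfonic acid in CH2Cl2 should promote 6-endo opening of the trisubstituted epoxide at the tertiary C4′ with inversion, which brings the material back to the route at 28 with the same configuration at all three centres.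

Step 7. After hydrogen transfer the neopentyl C18 iodide may fail to close onto oxygen, and acetyl hypoiodite may attack the enolisable methyl ketone, so that material stalls or is lost to α-iodination. The fallback sets out from 7 and uses the Barton nitrite photolysis, which needs no electrophilic iodine. Nitrosyl chloride in pyridine gives the 6α-nitrite ester F3. Irradiation in benzene transfers NO to C18 through the same six-membered transition state and, after tautomerisation, gives the 6α-hydroxy 18-oxime F4. NaNO2 in aqueous acetic acid converts the oxime into the cyclic 6α,18-hemiacetal F5, and RuCl3/NaIO4 oxidises this lactol to the lactone, so the route is rejoined at 11.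

Step 16. The C2′ methylene of the ketone 23 lies between the enone carbonyl and the C3′=C4′ alkene, and a prototropic shift of that alkene into conjugation during oxidation, chromatography or reduction would destroy the epoxidation substrate. The fallback sets out from 15 and 21 and avoids the ketone altogether. The coupling is run as a catalytic asymmetric CrCl2/NiCl2 reaction with a chiral oxazoline–sulfonamide ligand (CrCl2, ligand and Et3N premixed; NiCl2 complex as co-catalyst; Mn, Cp2ZrCl2, MeCN), using the ligand antipode that favours the 1′S carbinol, so that reagent control sets C1′ in the bond-forming step. It returns to the route at 24 and makes no new compound (F0).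

Further compounds
F1 | step 20 | (1′R)-1′-(2-methoxyprop-2-ylperoxy) (3′S,4′S)-epoxide | C=C([C@H](OOC(C)(C)OC)C[C@@H]3O[C@@]3(C)CCO[Si](c4ccccc4)(c5ccccc5)C(C)(C)C)CC[C@@H]1[C@@]2(C)CCC[C@@](C)(C(=O)OC)[C@@H]2[C@@H](O[Si](CC)(CC)CC)C[C@@]1(C)O[Si](CC)(CC)CC
F2 | step 20 | (1′R)-1′-hydroperoxy (3′S,4′S)-epoxide | C=C([C@H](OO)C[C@@H]3O[C@@]3(C)CCO[Si](c4ccccc4)(c5ccccc5)C(C)(C)C)CC[C@@H]1[C@@]2(C)CCC[C@@](C)(C(=O)OC)[C@@H]2[C@@H](O[Si](CC)(CC)CC)C[C@@]1(C)O[Si](CC)(CC)CC
F3 | step 7 | 6α-nitrite ester of 7 | CC(=O)CC[C@@H]1[C@@]2(C)CCCC(C)(C)[C@@H]2[C@@H](ON=O)C[C@@]1(C)O[Si](CC)(CC)CC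
F4 | step 7 | 6α-hydroxy-13-oxo-8α-(triethylsilyloxy)-14,15-dinorlabdan-18-al oxime | CC(=O)CC[C@@H]1[C@@]2(C)CCC[C@@](C)(C=NO)[C@@H]2[C@@H](O)C[C@@]1(C)O[Si](CC)(CC)CC
F5 | step 7 | 6α,18-epoxy-18-hydroxy-8α-(triethylsilyloxy)-14,15-dinorlabdan-13-one (lactol) | CC(=O)CC[C@@H]1[C@@]2(C)CCC[C@@]3(C)C(O)O[C@H]([C@H]23)C[C@@]1(C)O[Si](CC)(CC)CC
F0 | step 16 | none | none
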